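**Remarks before the route**

Assumption: atoms carry the numbering of the target (quinone carbonyls C1 and C4, hydroxyls at C2 and C5, aroyl group at C6, side chain at C7, primed numbers for ring A). Ring A is the resorcinol ring, ring B the benzenoid ring C4a–C5–C6–C7–C8–C8a, ring C the quinone ring and ring D the pyranone. Compounds 8, 9 and 20 are treated as catalogue chemicals.

Structure check: the two annulation partners map onto the naphthol without contradiction. The ester carbon of 7 becomes C5, its methyl carbon C8 and its methoxy groups end at C4, C2 and C1. C2 and C3 of 13 become C6 and C7, and the E descriptor of 13 agrees with its drawn geometry. No structure needed correction.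

Three weak points of the most direct execution are repaired:
- The methoxy group of 13 is placed by methanol addition to an ynone, so its position does not depend on selective enol etherification of a diketone.
- The doubly ortho-substituted amide is converted to the ester through its O-methyl imidate, not by direct hydrolysis.
- The quinone is not made with a cerium oxidant next to the free hydroxypyranone; it is made by aerobic oxidation of the triol after ether cleavage.

## Structural features

The target is a 2,5-dihydroxy-1,4-naphthoquinone in which quinone ring C is fused to benzenoid ring B. Ring B carries at C6 a 2,4-dihydroxy-6-methylbenzoyl group (ring A) and at C7 a methylene bridge to C6 of a 4-hydroxy-2H-pyran-2-one (ring D). There is no stereocentre, so the problem is one of constitution and crowding. The diaryl ketone sits between four ortho groups (C5–OH, C7–CH2, C2'–OH, C6'–CH3), which rules out late acylation at C6 or addition of an aryl metal to a C6 carbonyl derivative. The fragile parts are the 2-hydroxyquinone (base, nucleophiles, reductants), the hydroxypyranone (an enolised 1,3-dicarbonyl, easily oxidised and opened by strong nucleophiles) and the C7 methylene, which is doubly activated and lies 1,5 to the ketone. Five acidic hydroxyl groups make the free compound unsuitable for anionic chemistry, so the oxygens are carried as methyl ethers, ring C as a 1,2,4-trimethoxyarene and ring D as a dioxinone until the end. The real difficulty is the contiguous C5–O, C6–C(=O)Ar, C7–CH2 triad on ring B. The key step uses this triad: a C5 hydroxyl flanked by a C6 acyl group and a C7 carbon substituent, with hydrogen at C8, is the pattern of a 1-naphthol built from an ortho-toluate (ester carbon to C5, benzylic carbon to C8) and a β-alkoxy enone (α-carbon to C6, β-carbon to C7) whose carbonyl is the ring A ketone.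

## Logic of the disconnections

27 back to 25 (through 26). No skeletal bond is cut; six O–CH3 bonds are restored and ring C is returned to the arene oxidation level. The reason is that every acidic or oxidisable oxygen stays capped through the anionic and oxidative steps, and the quinone then arises from the 1,2,4-triol by aerobic oxidation, so no metal oxidant meets ring D. The gain is a precursor without quinone or free phenol. The demand is that six ethers are cleaved without harm to the lactone and the ketone, and that oxidation stops at the hydroxyquinone.

25 back to 23 (through 24). The lactone bond O1–C2 of ring D is cut and the ring is unfolded into a side-chain ketone and a dioxinone. The dioxinone is a neutral, storable precursor of the acylketene and already holds C2 to C5 of ring D. The gain is that ring D becomes a linear chain. The demand is that the ketene is captured by the enol oxygen of its own side chain faster than by anything else.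

23 back to 22, then to 19 and 20. After adjusting the ketone to the carbinol, the bond between the carbinol carbon (future C6 of ring D) and the neighbouring methylene (future C5 of ring D) is cut as an aldol bond. This separates a four-carbon catalogue unit from an arylacetaldehyde, so all but one of the ring D carbons arrive in one bond formation. The demand is γ-selective attack of a dienolate on an enolisable aldehyde while the diaryl ketone stays untouched.

19 back to 18, 17 and 16. Only functional groups change: aldehyde from primary alcohol, alcohol from benzyl ether, C5 methyl ether from the naphthol. The two-carbon arm has to pass through the annulation as an ether inert to strong base, and the naphthol is capped before oxidants and bases are used. The gain is that 16 is the direct product of the annulation. The demand is a hydrogenolysis that spares the diaryl ketone and an oxidation that stops at the aldehyde.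

16 back to 7 and 13. The bonds C7–C8 and C5–C6 are cut, which opens ring B. This is the only cut that creates the crowded triad in the bond-forming event itself, with the ketone already present in one partner. It divides the molecule into two benzene derivatives of similar size. The demand is conjugate addition in preference to carbonyl addition and to proton abstraction from C4 of 13.

13 back to 12, 11, then 8 and 9. First the C3–OCH3 bond is cut, then, after adjusting ketone to carbinol, the bond between the carbonyl carbon and the alkyne carbon. Adding the methoxy group to an ynone fixes it at C3 by construction and avoids a Claisen condensation with a β-alkoxy ester that can lose alkoxide. The gain is two catalogue pieces. The demand is a base mild enough that benzyloxide is not eliminated.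

7 back to 5, 3 and 1. The ester is traced to the tertiary amide, the ring–CH3 bond at C6 is cut, and the amide is traced to the acid. The acid has all three oxygens in place and only the methyl is missing; the position between the amide and the 5-methoxy group is the one a directed lithiation should reach. The demand is lithiation at C6 and not at C3, and a way to turn a doubly ortho-substituted amide into an ester.

## Other disconnections considered

Alternative 1: The cut lies in ring C, at C1–C8a and C4–C4a. Ring B, complete with C5 methoxy, C6 aroyl and a C7 acetate arm, would be carried as the ortho-silyl aryl triflate A1, and the four carbons and the C2 oxygen of ring C would come from 3-methoxyfuran A2. Fluoride would release the C4a≡C8a aryne from A1, and [4+2] addition across the 2,5-positions of A2 would give the oxygen-bridged adduct A3 (racemic; both bridgehead centres vanish on aromatisation).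
- In favour: the conditions are neutral and mild, which is better than the strongly basic step 7. The C7 arm is already at the acid oxidation level, an equal or better starting point for ring D than the benzyloxyethyl arm of 16. Ring C then needs only bridge opening and oxidation.
- Against: A1 is a pentasubstituted benzene that already contains the crowded triad and the diaryl ketone, so the central difficulty is moved into the precursor and not solved. The orientation of the cycloaddition rests on an electronic bias (the C5 methoxy group and the more nucleophilic C2 of A2), whereas in step 7 a wrong orientation is constitutionally impossible. The bridge of A3 must still be opened and oxidised so that carbonyls end at C1 and C4.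
- Comparison: mechanistically both plans are sound. Structurally the chosen plan attacks the hard ring and this one the easy ring. After the key step the step count is equal or slightly better here; before it, it is clearly worse because A1 needs a long linear sequence.

Alternative 2: Both bonds at the crowded edge are cut at once, C6–C(=O) and C7–CH2. The partners would be the ortho-silyl naphthyl triflate A4 and the ring A ketone A5, which bears the pyranonylmethyl group on its α-carbon. Fluoride would generate the C6≡C7 naphthalyne from A4. The enolate carbon of A5 would add to C7, remote from the C5 methoxy group; the aryl anion at C6 would close onto the ketone to a four-membered alkoxide, and fragmentation would insert the aryne into the CO–CH2 bond to give A6.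
- In favour: this is the most convergent plan. Both crowded bonds and the complete skeleton with ring D arise in one step, and A6 would be two operations from the target, against seven after 16. That is a clear advantage in post-key-step economy. The regiochemical argument is as good as in the chosen plan.
- Against: this insertion is established for β-keto esters and 1,3-diketones, whereas the methylene of A5 is activated on one side only through a vinylogous pyranone. The aryl anion would have to add to a carbonyl shielded by both ortho groups of ring A, so protonation to a simple α-arylation product is the likely diversion. The 2-pyranone of A5 is itself a diene for arynes. A4 needs its own multistep synthesis.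
- Comparison: structurally equal or better, since it sees the same adjacency and uses it more directly. Mechanistically it is less secure for this substrate class. Its step economy is better only if the insertion works.

Alternative 3: The cut lies in ring A, at C1'–C2' and C5'–C6'. The naphthalene with ring D would be carried as the but-2-ynoyl compound A7, and four carbons of ring A would come from the bis-silyloxy diene A8. On heating, the nucleophilic terminus of A8 would bond to the methyl-bearing β-carbon of A7 and the other terminus to the α-carbon; acid work-up would aromatise the adduct to A9 with ring A as a free resorcinol.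
- In favour: the crowded ketone is never made by bond formation at its carbonyl carbon, and the orientation follows from the polarity of both partners. Ring A arrives unprotected, so two fewer ethers have to be cleaved; on that point it is better than the chosen plan.
- Against: A7 already contains the C5/C6/C7-substituted ring B, whose construction would need an annulation of the kind chosen here, so this step is added and replaces nothing. An internal ynone with a β-methyl group next to a di-ortho-substituted aryl ketone is a sluggish dienophile. The pyranone can compete as a cycloaddition partner. The free resorcinol of A9 would not tolerate a later oxidative demethylation of ring C.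
- Comparison: mechanistically equal, structurally inferior because ring A comes at no cost from 9 in the chosen plan, and worse in step economy.

Key step: step 7

## Route

Step 1
Reactants: 1 2,4,5-trimethoxybenzoic acid
Product: 3 N,N-diethyl-2,4,5-trimethoxybenzamide, via acid chloride 2 (not isolated)
Conditions: (COCl)2, cat. DMF, CH2Cl2, 0 °C → rt; then Et2NH, aq. NaOH, CH2Cl2, 0 °C
Reagents that add atoms: diethylamine, CCNCC
Why: Acid chloride formation through the chloroiminium catalyst followed by Schotten–Baumann amidation; the diethylamide is the strongest simple director for step 2.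

Step 2
Reactants: 3 N,N-diethyl-2,4,5-trimethoxybenzamide
Product: 5 N,N-diethyl-2,4,5-trimethoxy-6-methylbenzamide, via aryllithium 4 (not isolated)
Conditions: s-BuLi, TMEDA, THF, −78 °C; then MeI, −78 °C → rt
Reagents that add atoms: iodomethane, CI
Why: Directed ortho-metalation; the amide oxygen delivers the base to C6, the only position flanked by the amide and a methoxy group, in preference to C3 between two weaker methoxy directors, and the aryllithium is methylated by SN2 on iodomethane.

Step 3
Reactants: 5 N,N-diethyl-2,4,5-trimethoxy-6-methylbenzamide
Product: 7 methyl 2,4,5-trimethoxy-6-methylbenzoate, via imidate salt 6 (not isolated)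
Conditions: Me3OBF4, CH2Cl2, rt; then sat. aq. NaHCO3, MeOH, rt
Reagents that add atoms: trimethyloxonium tetrafluoroborate, C[O+](C)C.F[B-](F)(F)F; water, O
Why: O-Methylation of the exposed amide oxygen gives an alkoxyiminium salt whose hydrolysis expels diethylamine and leaves the methyl ester; the activated iminium carbon accepts water where the neutral, doubly shielded amide carbonyl would not.

Step 4
Reactants: 8 4-(benzyloxy)but-1-yne; 9 2,4-dimethoxy-6-methylbenzaldehyde
Product: 11 rac-5-(benzyloxy)-1-(2,4-dimethoxy-6-methylphenyl)pent-2-yn-1-ol, via lithium acetylide 10 (not isolated)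
Conditions: n-BuLi, THF, −78 °C; then 9, −78 → 0 °C; H2O
Reagents that add atoms: none
Why: 1,2-Addition of a lithium acetylide to an aromatic aldehyde; the carbinol centre forms as a racemate and ceases to be a stereocentre in step 5.

Step 5
Reactants: 11 rac-5-(benzyloxy)-1-(2,4-dimethoxy-6-methylphenyl)pent-2-yn-1-ol
Product: 12 5-(benzyloxy)-1-(2,4-dimethoxy-6-methylphenyl)pent-2-yn-1-one
Conditions: MnO2, CH2Cl2, rt
Reagents that add atoms: none
Why: MnO2 oxidation of a benzylic and propargylic alcohol to the ynone under neutral conditions that leave the benzyl ether and the electron-rich arene untouched.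

Step 6
Reactants: 12 5-(benzyloxy)-1-(2,4-dimethoxy-6-methylphenyl)pent-2-yn-1-one
Product: 13 (E)-5-(benzyloxy)-1-(2,4-dimethoxy-6-methylphenyl)-3-methoxypent-2-en-1-one
Conditions: NaOMe (0.1 equiv), MeOH, 0 °C → rt
Reagents that add atoms: methanol, CO
Why: Base-catalysed oxa-Michael addition of methanol to the ynone puts the methoxy group on C3 by construction; reversible addition should settle on the more stable E isomer, and either isomer would give the same naphthol in step 7.

Step 7
Reactants: 7 methyl 2,4,5-trimethoxy-6-methylbenzoate; 13 (E)-5-(benzyloxy)-1-(2,4-dimethoxy-6-methylphenyl)-3-methoxypent-2-en-1-one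
Product: 16 [7-(2-benzyloxyethyl)-5-hydroxy-1,2,4-trimethoxynaphthalen-6-yl](2,4-dimethoxy-6-methylphenyl)methanone (target numbering), via toluate anion 14 (not isolated), via methoxytetralone adduct 15 (not isolated)
Conditions: 7 (2 equiv), LiN(iPr)2 (2 equiv), THF, −78 °C; then 13 (1 equiv), −78 °C → rt; aq. HCl
Reagents that add atoms: none
Why: LiN(iPr)2 removes a proton from the methyl group of 7 ortho to the ester and gives the benzylic anion 14. This anion adds in a conjugate sense to C3 of 13, the methoxy-bearing β-carbon, which forms the C7–C8 bond and an enolate at the future C6. The enolate carbon then attacks the neighbouring ester carbonyl in a 6-(enolexo)-exo-trig Dieckmann closure that forms the C5–C6 bond and ring B, with loss of methoxide, to give the β-diketone 15 as its enolate. E1cB loss of methoxide from C7 and tautomerisation aromatise ring B, and the chelated lithium naphtholate is the sink that pulls the reversible steps forward. The closest known reaction type is the Staunton–Weinreb annulation of ortho-toluate anions with β-alkoxy enones and 4-methoxy-2-pyranones. No stereocentre survives, because C6 and C7 of 15 both become aromatic carbons. The step needs 1,4- over 1,2-addition, which the 2'-methoxy and 6'-methyl groups of ring A secure by shielding the carbonyl carbon, and it needs addition to win over proton abstraction at C4 of 13, which is favoured by −78 °C and by using a second equivalent of 14 as the base for the acidic intermediates so that no free amide base is present. The orientation cannot be wrong, since only the ester carbon can become C5 and only the benzylic carbon C8, which places the three methoxy groups of 7 at C1, C2 and C4.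

Step 8
Reactants: 16 [7-(2-benzyloxyethyl)-5-hydroxy-1,2,4-trimethoxynaphthalen-6-yl](2,4-dimethoxy-6-methylphenyl)methanone
Product: 17 [7-(2-benzyloxyethyl)-1,2,4,5-tetramethoxynaphthalen-6-yl](2,4-dimethoxy-6-methylphenyl)methanone
Conditions: MeI, K2CO3, DMF, 50 °C
Reagents that add atoms: iodomethane, CI
Why: Williamson O-methylation of the chelated naphthol in a dipolar aprotic solvent; capping the phenol protects the electron-rich naphthol from the oxidants and bases of steps 10 to 12.

Step 9
Reactants: 17 [7-(2-benzyloxyethyl)-1,2,4,5-tetramethoxynaphthalen-6-yl](2,4-dimethoxy-6-methylphenyl)methanone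
Product: 18 (2,4-dimethoxy-6-methylphenyl)[7-(2-hydroxyethyl)-1,2,4,5-tetramethoxynaphthalen-6-yl]methanone
Conditions: H2 (1 atm), Pd(OH)2/C, EtOAc/EtOH, rt
Reagents that add atoms: none
Why: Hydrogenolysis of the benzyl ether; the diaryl ketone is shielded by four ortho substituents and should not be reduced under neutral conditions at 1 atm.

Step 10
Reactants: 18 (2,4-dimethoxy-6-methylphenyl)[7-(2-hydroxyethyl)-1,2,4,5-tetramethoxynaphthalen-6-yl]methanone
Product: 19 2-[6-(2,4-dimethoxy-6-methylbenzoyl)-1,2,4,5-tetramethoxynaphthalen-7-yl]acetaldehyde
Conditions: DMP, pyridine, CH2Cl2, 0 °C → rt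
Reagents that add atoms: none
Why: Dess–Martin oxidation of a primary alcohol to the aldehyde under buffered, non-aqueous conditions that avoid over-oxidation and enolisation of the arylacetaldehyde, which is used directly.

Step 11
Reactants: 19 2-[6-(2,4-dimethoxy-6-methylbenzoyl)-1,2,4,5-tetramethoxynaphthalen-7-yl]acetaldehyde; 20 2,2,6-trimethyl-4H-1,3-dioxin-4-one
Product: 22 rac-6-{3-[6-(2,4-dimethoxy-6-methylbenzoyl)-1,2,4,5-tetramethoxynaphthalen-7-yl]-2-hydroxypropyl}-2,2-dimethyl-4H-1,3-dioxin-4-one, via lithium dienolate 21 (not isolated)
Conditions: 20 (3 equiv), LiN(iPr)2 (3 equiv), THF, −78 °C; then 19, −78 °C; AcOH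
Reagents that add atoms: none
Why: Vinylogous aldol addition in which the dienolate reacts at its γ-carbon with the aldehyde at −78 °C while the crowded diaryl ketone is not attacked; the carbinol centre forms as a racemate and disappears in step 12.

Step 12
Reactants: 22 rac-6-{3-[6-(2,4-dimethoxy-6-methylbenzoyl)-1,2,4,5-tetramethoxynaphthalen-7-yl]-2-hydroxypropyl}-2,2-dimethyl-4H-1,3-dioxin-4-one
Product: 23 6-{3-[6-(2,4-dimethoxy-6-methylbenzoyl)-1,2,4,5-tetramethoxynaphthalen-7-yl]-2-oxopropyl}-2,2-dimethyl-4H-1,3-dioxin-4-one
Conditions: DMP, pyridine, CH2Cl2, rt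
Reagents that add atoms: none
Why: Dess–Martin oxidation of the secondary alcohol to the ketone under neutral conditions that spare the acid- and base-sensitive keto-dioxinone.

Step 13
Reactants: 23 6-{3-[6-(2,4-dimethoxy-6-methylbenzoyl)-1,2,4,5-tetramethoxynaphthalen-7-yl]-2-oxopropyl}-2,2-dimethyl-4H-1,3-dioxin-4-one
Product: 25 6-{[6-(2,4-dimethoxy-6-methylbenzoyl)-1,2,4,5-tetramethoxynaphthalen-7-yl]methyl}-4-hydroxy-2H-pyran-2-one, via acylketene 24 (not isolated)
Conditions: toluene, 110 °C
Reagents that add atoms: none
Why: Thermal retro-[4+2] fragmentation of the dioxinone releases acetone and an acylketene, which the enol oxygen of the side-chain ketone captures in a six-membered closure to give the 4-hydroxy-2-pyranone, a known route from keto-dioxinones to 6-substituted hydroxypyranones.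

Step 14
Reactants: 25 6-{[6-(2,4-dimethoxy-6-methylbenzoyl)-1,2,4,5-tetramethoxynaphthalen-7-yl]methyl}-4-hydroxy-2H-pyran-2-one
Product: 27 6-(2,4-dihydroxy-6-methylbenzoyl)-2,5-dihydroxy-7-[(4-hydroxy-2-oxo-2H-pyran-6-yl)methyl]naphthalene-1,4-dione (CNP0158797.0), via naphthalenetetraol 26 (not isolated)
Conditions: BBr3 (excess), CH2Cl2, −78 °C → rt; H2O, 0 °C; then air (O2), EtOAc/aq. phosphate buffer pH 7, rt
Reagents that add atoms: none
Why: BBr3 cleaves all six aryl methyl ethers by bromide attack on the O-methyl of the boron-complexed ether, and the 1,2,4-trihydroxy ring of 26 is a hydroxyhydroquinone that O2 oxidises to the 2-hydroxy-1,4-quinone; the 1,2- and 1,4-quinone forms are tautomers, so only one product is possible, and no metal oxidant meets ring D or the ring A resorcinol.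

## Compound list

1 | 2,4,5-trimethoxybenzoic acid | COc1cc(OC)c(C(=O)O)cc1OC | starting material
2 | 2,4,5-trimethoxybenzoyl chloride | COc1cc(OC)c(C(Cl)=O)cc1OC | intermediate (not isolated)
3 | N,N-diethyl-2,4,5-trimethoxybenzamide | CCN(CC)C(=O)c1cc(OC)c(OC)cc1OC | intermediate
4 | 6-lithio-N,N-diethyl-2,4,5-trimethoxybenzamide (lithium on the carbon between the amide and the 5-methoxy group) | [Li]c1c(C(=O)N(CC)CC)c(OC)cc(OC)c1OC | intermediate (not isolated)
5 | N,N-diethyl-2,4,5-trimethoxy-6-methylbenzamide | CCN(CC)C(=O)c1c(C)c(OC)c(OC)cc1OC | intermediate
6 | N-ethyl-N-[methoxy(2,4,5-trimethoxy-6-methylphenyl)methylidene]ethanaminium tetrafluoroborate | CC[N+](CC)=C(OC)c1c(C)c(OC)c(OC)cc1OC.F[B-](F)(F)F | intermediate (not isolated)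
7 | methyl 2,4,5-trimethoxy-6-methylbenzoate | COC(=O)c1c(C)c(OC)c(OC)cc1OC | intermediate
8 | 4-(benzyloxy)but-1-yne | C#CCCOCc1ccccc1 | starting material
9 | 2,4-dimethoxy-6-methylbenzaldehyde | COc1cc(C)c(C=O)c(OC)c1 | starting material
10 | lithium 4-(benzyloxy)but-1-yn-1-ide | [Li]C#CCCOCc1ccccc1 | intermediate (not isolated)
11 | rac-5-(benzyloxy)-1-(2,4-dimethoxy-6-methylphenyl)pent-2-yn-1-ol | COc1cc(C)c(C(O)C#CCCOCc2ccccc2)c(OC)c1 | intermediate
12 | 5-(benzyloxy)-1-(2,4-dimethoxy-6-methylphenyl)pent-2-yn-1-one | COc1cc(C)c(C(=O)C#CCCOCc2ccccc2)c(OC)c1 | intermediate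
13 | (E)-5-(benzyloxy)-1-(2,4-dimethoxy-6-methylphenyl)-3-methoxypent-2-en-1-one | COc1cc(C)c(C(=O)/C=C(/OC)CCOCc2ccccc2)c(OC)c1 | intermediate
14 | methyl 2-(lithiomethyl)-3,4,6-trimethoxybenzoate (benzylic anion of 7) | [Li]Cc1c(C(=O)OC)c(OC)cc(OC)c1OC | intermediate (not isolated)
15 | 7-(2-benzyloxyethyl)-6-(2,4-dimethoxy-6-methylbenzoyl)-1,2,4,7-tetramethoxy-7,8-dihydronaphthalen-5(6H)-one (target numbering; diastereomer mixture, present as its lithium enolate) | COc1cc(OC)c2c(c1OC)CC(OC)(CCOCc1ccccc1)C(C(=O)c1c(C)cc(OC)cc1OC)C2=O | intermediate (not isolated)
16 | [7-(2-benzyloxyethyl)-5-hydroxy-1,2,4-trimethoxynaphthalen-6-yl](2,4-dimethoxy-6-methylphenyl)methanone | COc1cc(OC)c2c(O)c(C(=O)c3c(C)cc(OC)cc3OC)c(CCOCc3ccccc3)cc2c1OC | intermediate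
17 | [7-(2-benzyloxyethyl)-1,2,4,5-tetramethoxynaphthalen-6-yl](2,4-dimethoxy-6-methylphenyl)methanone | COc1cc(OC)c2c(OC)c(C(=O)c3c(C)cc(OC)cc3OC)c(CCOCc3ccccc3)cc2c1OC | intermediate
18 | (2,4-dimethoxy-6-methylphenyl)[7-(2-hydroxyethyl)-1,2,4,5-tetramethoxynaphthalen-6-yl]methanone | COc1cc(OC)c2c(OC)c(C(=O)c3c(C)cc(OC)cc3OC)c(CCO)cc2c1OC | intermediate
19 | 2-[6-(2,4-dimethoxy-6-methylbenzoyl)-1,2,4,5-tetramethoxynaphthalen-7-yl]acetaldehyde | COc1cc(OC)c2c(OC)c(C(=O)c3c(C)cc(OC)cc3OC)c(CC=O)cc2c1OC | intermediate
20 | 2,2,6-trimethyl-4H-1,3-dioxin-4-one | CC1=CC(=O)OC(C)(C)O1 | starting material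
21 | lithium 2,2-dimethyl-6-methylidene-6H-1,3-dioxin-4-olate | C=C1C=C(O[Li])OC(C)(C)O1 | intermediate (not isolated)
22 | rac-6-{3-[6-(2,4-dimethoxy-6-methylbenzoyl)-1,2,4,5-tetramethoxynaphthalen-7-yl]-2-hydroxypropyl}-2,2-dimethyl-4H-1,3-dioxin-4-one | COc1cc(OC)c2c(OC)c(C(=O)c3c(C)cc(OC)cc3OC)c(CC(O)CC3=CC(=O)OC(C)(C)O3)cc2c1OC | intermediate
23 | 6-{3-[6-(2,4-dimethoxy-6-methylbenzoyl)-1,2,4,5-tetramethoxynaphthalen-7-yl]-2-oxopropyl}-2,2-dimethyl-4H-1,3-dioxin-4-one | COc1cc(OC)c2c(OC)c(C(=O)c3c(C)cc(OC)cc3OC)c(CC(=O)CC3=CC(=O)OC(C)(C)O3)cc2c1OC | intermediate
24 | 6-[6-(2,4-dimethoxy-6-methylbenzoyl)-1,2,4,5-tetramethoxynaphthalen-7-yl]hex-1-ene-1,3,5-trione (acylketene) | COc1cc(OC)c2c(OC)c(C(=O)c3c(C)cc(OC)cc3OC)c(CC(=O)CC(=O)C=C=O)cc2c1OC | intermediate (not isolated)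
25 | 6-{[6-(2,4-dimethoxy-6-methylbenzoyl)-1,2,4,5-tetramethoxynaphthalen-7-yl]methyl}-4-hydroxy-2H-pyran-2-one | COc1cc(OC)c2c(OC)c(C(=O)c3c(C)cc(OC)cc3OC)c(Cc3cc(O)cc(=O)o3)cc2c1OC | intermediate
26 | 6-{[6-(2,4-dihydroxy-6-methylbenzoyl)-1,2,4,5-tetrahydroxynaphthalen-7-yl]methyl}-4-hydroxy-2H-pyran-2-one | Cc1cc(O)cc(O)c1C(=O)c1c(Cc2cc(O)cc(=O)o2)cc2c(O)c(O)cc(O)c2c1O | intermediate (not isolated)
27 | 6-(2,4-dihydroxy-6-methylbenzoyl)-2,5-dihydroxy-7-[(4-hydroxy-2-oxo-2H-pyran-6-yl)methyl]naphthalene-1,4-dione | Cc1cc(O)cc(O)c1C(=O)c1c(Cc2cc(O)cc(=O)o2)cc2c(c1O)C(=O)C=C(O)C2=O | target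

## Step count and least certain steps

Total: 14 steps. Longest linear sequence: 11 steps (steps 1 to 3 or steps 4 to 6, then steps 7 to 14).

Step 7 (key step). The likely failure is proton transfer from C4 of 13 to the benzylic anion, followed by expulsion of benzyloxide, because the β-carbon of 13 is fully substituted and donor-stabilised and therefore slow to accept the nucleophile; self-condensation of the anion on its own ester could also compete. The fallback changes the acceptor class. It sets out from ynone 12 and from 7, deprotonated as before. Conjugate addition to the sp-hybridised β-carbon of 12 gives an allenolate whose α-carbon closes on the ester, and tautomerisation of the resulting naphthalenone gives 16 directly, with no enol ether and no methanol elimination. It comes back to the route at 16 and makes no compound outside the compound list (F0).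

Step 2. The likely failure is leakage of the metalation to C3 between the two methoxy groups, or addition of the alkyllithium to the amide. The fallback sets out from 9 and replaces lithiation by electrophilic substitution. Baeyer–Villiger oxidation (mCPBA, CH2Cl2) gives 2,4-dimethoxy-6-methylphenyl formate F1, and methanolysis (K2CO3, MeOH) gives 2,4-dimethoxy-6-methylphenol F2. O-Methylation (MeI, K2CO3) gives 1,2,5-trimethoxy-3-methylbenzene F3. Bromination with NBS in MeCN, at the free position para to the 1-methoxy group and between the methyl and the 5-methoxy group, gives 2-bromo-1,4,5-trimethoxy-3-methylbenzene F4. Bromine–lithium exchange (n-BuLi, THF, −78 °C) and quenching with methyl chloroformate returns to the route at 7.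

Step 3. The likely failure is stalling of the hydrolysis at the shielded imidate carbon, or reversion to the amide by loss of the O-methyl group. The fallback sets out from 5. Partial reduction with Cp2Zr(H)Cl (THF, rt), in which only hydride has to reach the carbonyl, gives 2,4,5-trimethoxy-6-methylbenzaldehyde F5. Oxidation with NaClO2 (NaH2PO4, 2-methyl-2-butene, t-BuOH/H2O) gives 2,4,5-trimethoxy-6-methylbenzoic acid F6, and alkylation of its carboxylate (MeI, K2CO3, DMF) returns to the route at 7.

Step 11. The likely failure is proton transfer from the acidic α-position of 19 to the dienolate in competition with addition, and to a lesser degree attack through the α- instead of the γ-carbon of the dienolate. The fallback sets out from 19 and changes the bond-forming reaction from aldol to acylation. Oxidation with NaClO2 gives 2-[6-(2,4-dimethoxy-6-methylbenzoyl)-1,2,4,5-tetramethoxynaphthalen-7-yl]acetic acid F7. Activation with CDI in THF gives the acyl imidazolide 2-[6-(2,4-dimethoxy-6-methylbenzoyl)-1,2,4,5-tetramethoxynaphthalen-7-yl]-1-(1H-imidazol-1-yl)ethan-1-one F8. C-Acylation of the lithium dienolate 21 (excess, −78 °C) with F8 gives 23 directly; enolisation of F8 is not a dead end, because the derived ketene is still an acylating agent. The fallback comes back at 23 and removes steps 11 and 12.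

Step 14. The likely failures are incomplete cleavage of the 4'-methoxy group para to the ketone, Lewis-acid-promoted condensation of the ring D enol or the bridging methylene with the C6 ketone, and over-oxidation of the polyphenol by the peroxide formed in the aerobic stage. The fallback sets out from 23 and fixes the quinone oxidation level while ring D is still masked. Oxidative demethylation with (NH4)2Ce(NO3)6 in MeCN/H2O at 0 °C gives 6-{3-[6-(2,4-dimethoxy-6-methylbenzoyl)-2,5-dimethoxy-1,4-dioxo-1,4-dihydronaphthalen-7-yl]-2-oxopropyl}-2,2-dimethyl-4H-1,3-dioxin-4-one F9. Thermolysis in toluene at 110 °C gives 6-(2,4-dimethoxy-6-methylbenzoyl)-7-[(4-hydroxy-2-oxo-2H-pyran-6-yl)methyl]-2,5-dimethoxynaphthalene-1,4-dione F10. BBr3 (CH2Cl2, −78 → 0 °C) then has only four ethers to cleave (C2 vinylogous ester, C5 peri, C2' and C4') and gives 27 without an air-sensitive polyphenol on the way.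

## Further compounds

F0 | step 7 | none | none
F1 | step 2 | 2,4-dimethoxy-6-methylphenyl formate | COc1cc(C)c(OC=O)c(OC)c1
F2 | step 2 | 2,4-dimethoxy-6-methylphenol | COc1cc(C)c(O)c(OC)c1
F3 | step 2 | 1,2,5-trimethoxy-3-methylbenzene | COc1cc(C)c(OC)c(OC)c1
F4 | step 2 | 2-bromo-1,4,5-trimethoxy-3-methylbenzene | COc1cc(OC)c(Br)c(C)c1OC
F5 | step 3 | 2,4,5-trimethoxy-6-methylbenzaldehyde | COc1cc(OC)c(C=O)c(C)c1OC
F6 | step 3 | 2,4,5-trimethoxy-6-methylbenzoic acid | COc1cc(OC)c(C(=O)O)c(C)c1OC
F7 | step 11 | 2-[6-(2,4-dimethoxy-6-methylbenzoyl)-1,2,4,5-tetramethoxynaphthalen-7-yl]acetic acid | COc1cc(OC)c2c(OC)c(C(=O)c3c(C)cc(OC)cc3OC)c(CC(=O)O)cc2c1OC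
F8 | step 11 | 2-[6-(2,4-dimethoxy-6-methylbenzoyl)-1,2,4,5-tetramethoxynaphthalen-7-yl]-1-(1H-imidazol-1-yl)ethan-1-one | COc1cc(OC)c2c(OC)c(C(=O)c3c(C)cc(OC)cc3OC)c(CC(=O)n3ccnc3)cc2c1OC
F9 | step 14 | 6-{3-[6-(2,4-dimethoxy-6-methylbenzoyl)-2,5-dimethoxy-1,4-dioxo-1,4-dihydronaphthalen-7-yl]-2-oxopropyl}-2,2-dimethyl-4H-1,3-dioxin-4-one | COC1=CC(=O)c2c(OC)c(C(=O)c3c(C)cc(OC)cc3OC)c(CC(=O)CC3=CC(=O)OC(C)(C)O3)cc2C1=O
F10 | step 14 | 6-(2,4-dimethoxy-6-methylbenzoyl)-7-[(4-hydroxy-2-oxo-2H-pyran-6-yl)methyl]-2,5-dimethoxynaphthalene-1,4-dione | COC1=CC(=O)c2c(OC)c(C(=O)c3c(C)cc(OC)cc3OC)c(Cc3cc(O)cc(=O)o3)cc2C1=O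
A1 | alternative 1 | methyl 2-[2-(2,4-dimethoxy-6-methylbenzoyl)-3-methoxy-5-{[(trifluoromethyl)sulfonyl]oxy}-4-(trimethylsilyl)phenyl]acetate | COC(=O)Cc1cc(OS(=O)(=O)C(F)(F)F)c([Si](C)(C)C)c(OC)c1C(=O)c1c(C)cc(OC)cc1OC
A2 | alternative 1 | 3-methoxyfuran | COc1ccoc1
A3 | alternative 1 | methyl 2-[6-(2,4-dimethoxy-6-methylbenzoyl)-2,5-dimethoxy-1,4-dihydro-1,4-epoxynaphthalen-7-yl]acetate (target numbering; racemic, one enantiomer drawn) | COC1=C[C@H]2O[C@@H]1c1cc(CC(=O)OC)c(C(=O)c3c(C)cc(OC)cc3OC)c(OC)c12
A4 | alternative 2 | 1,2,4,5-tetramethoxy-6-(trimethylsilyl)naphthalen-7-yl trifluoromethanesulfonate (target numbering) | COc1cc(OC)c2c(OC)c([Si](C)(C)C)c(OS(=O)(=O)C(F)(F)F)cc2c1OC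
A5 | alternative 2 | 6-[2-(2,4-dimethoxy-6-methylphenyl)-2-oxoethyl]-4-methoxy-2H-pyran-2-one | COc1cc(C)c(C(=O)Cc2cc(OC)cc(=O)o2)c(OC)c1
A6 | alternative 2 | (2,4-dimethoxy-6-methylphenyl)[1,2,4,5-tetramethoxy-7-((4-methoxy-2-oxo-2H-pyran-6-yl)methyl)naphthalen-6-yl]methanone | Cc1cc(OC)cc(OC)c1C(=O)c1c(Cc2cc(OC)cc(=O)o2)cc2c(OC)c(OC)cc(OC)c2c1OC
A7 | alternative 3 | 1-[1,2,4,5-tetramethoxy-7-((4-methoxy-2-oxo-2H-pyran-6-yl)methyl)naphthalen-6-yl]but-2-yn-1-one (target numbering) | CC#CC(=O)c1c(Cc2cc(OC)cc(=O)o2)cc2c(OC)c(OC)cc(OC)c2c1OC
A8 | alternative 3 | (1Z)-1-methoxy-1,3-bis(trimethylsilyloxy)buta-1,3-diene | CO/C(O[Si](C)(C)C)=C/C(=C)O[Si](C)(C)C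
A9 | alternative 3 | (2,4-dihydroxy-6-methylphenyl)[1,2,4,5-tetramethoxy-7-((4-methoxy-2-oxo-2H-pyran-6-yl)methyl)naphthalen-6-yl]methanone | Cc1cc(O)cc(O)c1C(=O)c1c(Cc2cc(OC)cc(=O)o2)cc2c(OC)c(OC)cc(OC)c2c1OC
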